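## Retrosynthetic overview

1. Both 2H-pyran-2-one rings are annulated last and together (mono-O-demethylation, ortho-formylation, ketene-ylide Wittig lactonisation) on a bis(2,6-dimethoxyphenyl) diene. Each 2,6-dimethoxyphenyl group is a latent 7-methoxycoumarin-8-yl unit; its two methoxy groups are equivalent and one can be removed with thiolate, without acid.
2. The E alkene Ca=Cb is cut by Julia–Kocienski olefination into a C1 carbaldehyde and a 2,6-dimethoxybenzyl tetrazolyl sulfone.
3. The C4 methyl comes from an enol triflate. The C6 aryl comes from conjugate addition to a cyclohex-2-enone, delivered by the alkoxide of the C1 hydroxymethyl arm so that aryl and Ca end up cis.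
4. The strategy rests on reading the carbocycle C1 (quaternary; CH3 and the Ca=Cb–aryl arm), C2, C3, C4(CH3)=C5, C6(H)(aryl) as a 4,4-disubstituted cyclohex-2-enone (C=O at C4, alkene C5=C6). This ring is made by an amine-catalysed asymmetric Robinson annulation of racemic 3-silyloxy-2-methylpropanal (C6, C1, Ca) with but-3-en-2-one (C2–C5).
5. Ring order: the cyclohexene ring first, in one step; the two pyranone rings in the final step.

Key step: step 3

Assumption: for a methyl/silyloxymethyl pair the sense of induction of the amine catalyst cannot be predicted safely from aryl/methyl cases, so the antipode (quinine- or quinidine-derived) that gives the (S)-enone is fixed in a trial run; the steps are written for that antipode.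

## Route

Step 1
Reactants: 1 methyl 3-hydroxy-2-methylpropanoate (racemic)
Product: 2 methyl 3-[(tert-butyldimethylsilyl)oxy]-2-methylpropanoate (racemic)
Conditions: TBSCl, imidazole, DMF, 0 °C → rt
Reagents that add atoms: tert-butyldimethylsilyl chloride, CC(C)(C)[Si](C)(C)Cl
Why: Silylation of a primary alcohol under imidazole catalysis is routine, and the racemate suffices because this stereocentre is erased in step 3.

Step 2
Reactants: 2 methyl 3-[(tert-butyldimethylsilyl)oxy]-2-methylpropanoate
Product: 3 3-[(tert-butyldimethylsilyl)oxy]-2-methylpropanal (racemic)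
Conditions: DIBAL-H (1.05 equiv), CH2Cl2, −78 °C; MeOH, then aq. Rochelle salt
Reagents that add atoms: none
Why: Partial ester reduction; the aluminium hemiacetal is stable at −78 °C (helped by chelation to the β-silyloxy oxygen) and should collapse to the aldehyde only on work-up.

Step 3
Reactants: 3 3-[(tert-butyldimethylsilyl)oxy]-2-methylpropanal (racemic); 4 but-3-en-2-one (1.5 equiv)
Product: 6 (S)-4-{[(tert-butyldimethylsilyl)oxy]methyl}-4-methylcyclohex-2-en-1-one, via keto-aldehyde 5 (not isolated)
Conditions: 9-amino-9-deoxy-epi-quinine or its quinidine-derived pseudo-enantiomer (20 mol%), PhCO2H (40 mol%), toluene, rt, then 50 °C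
Reagents that add atoms: none
Why: The primary amine condenses with racemic 3 to an imine that tautomerises to the trisubstituted enamine, which erases the α-stereocentre so that both enantiomers of 3 enter one pathway; the enamine adds to acid-activated but-3-en-2-one, forming C1–C2 and, after hydrolysis, keto-aldehyde 5. The closest known reaction type is the primary-amine-catalysed asymmetric Robinson annulation of α,α-disubstituted aldehydes with methyl vinyl ketone to 4,4-disubstituted cyclohex-2-enones. The ring closes by a 6-(enolendo)-exo-trig aldol addition of the methyl-ketone enamine or enol onto the formyl (or iminium) carbon, and E1cB dehydration then gives the C5=C6 alkene. The quaternary stereocentre C1 is fixed in the Michael step by the enamine geometry (the bulkier silyloxymethyl group anti to nitrogen) together with the enamine face left open by the catalyst, whose quinuclidinium site holds the enone by hydrogen bonding. The step needs enantiofacial discrimination between an α-methyl and an α-silyloxymethyl group, which the bulk of the TBS ether is meant to secure, and a single cyclisation mode, which is certain because 5 has no α-hydrogen on the aldehyde side and only the ketone methyl can reach the formyl carbon through a six-membered ring. β-Elimination of silanolate from the enamine should be held back by the poor leaving-group ability of the silyloxy group under the weakly acidic conditions.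

Step 4
Reactants: 6 (S)-4-{[(tert-butyldimethylsilyl)oxy]methyl}-4-methylcyclohex-2-en-1-one
Product: 7 (S)-4-(hydroxymethyl)-4-methylcyclohex-2-en-1-one
Conditions: HF·pyridine, THF, 0 °C → rt
Reagents that add atoms: none
Why: Fluoride cleaves the Si–O bond under mildly acidic conditions, so the γ-hydroxymethyl enone is never exposed to base that could cause vinylogous retro-aldol loss of formaldehyde.

Step 5
Reactants: 8 2-bromo-1,3-dimethoxybenzene
Product: 9 (2,6-dimethoxyphenyl)magnesium bromide (THF solution)
Conditions: Mg turnings (I2-activated), THF, 40 °C → rt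
Reagents that add atoms: magnesium, [Mg]
Why: Grignard formation by magnesium insertion into the aryl bromide; the two ortho methoxy groups stabilise the reagent by coordination.

Step 6
Reactants: 7 (S)-4-(hydroxymethyl)-4-methylcyclohex-2-en-1-one; 9 (2,6-dimethoxyphenyl)magnesium bromide (3.2 equiv)
Product: 11 {[(1S,2R)-2-(2,6-dimethoxyphenyl)-1-methyl-4-(trimethylsilyloxy)cyclohex-3-en-1-yl]methoxy}trimethylsilane, via magnesium enolate alkoxide 10 (not isolated)
Conditions: THF, −78 → 0 °C; then TMSCl (6 equiv), Et3N, DMPU, −78 → 0 °C; cold pH 7 buffer/pentane work-up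
Reagents that add atoms: chlorotrimethylsilane, C[Si](C)(C)Cl
Why: Proposed new method: the first equivalent of 9 deprotonates the hydroxyl, the bromomagnesium alkoxide exchanges with further 9 to an aryl(alkoxy)magnesium species, and the aryl group is handed to C6 through a six-membered O–Mg–C(aryl)···C6–C1–Ca array that exists only on the face carrying Ca and cannot reach the carbonyl carbon, so 1,4-addition syn to the hydroxymethyl arm should result (aryl cis to Ca, new C6 stereocentre R, controlled by C1), and the enolate is captured regiospecifically as the C4=C5 silyl enol ether together with the alkoxide; the closest known reaction type is the alkoxide-directed conjugate addition of Grignard reagents to 4-oxido-cyclohex-2-enones (quinol alkoxides) and γ-hydroxy alkenenitriles, extended here by one carbon in the tether and to a di-ortho-substituted aryl group.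

Step 7
Reactants: 11 {[(1S,2R)-2-(2,6-dimethoxyphenyl)-1-methyl-4-(trimethylsilyloxy)cyclohex-3-en-1-yl]methoxy}trimethylsilane
Product: 13 (3R,4S)-3-(2,6-dimethoxyphenyl)-4-methyl-4-[(trimethylsilyloxy)methyl]cyclohex-1-en-1-yl trifluoromethanesulfonate, via lithium enolate 12 (not isolated)
Conditions: MeLi (1.05 equiv), THF, 0 °C; then PhNTf2, −78 °C → rt
Reagents that add atoms: N-phenylbis(trifluoromethanesulfonimide), O=S(=O)(N(c1ccccc1)S(=O)(=O)C(F)(F)F)C(F)(F)F
Why: Methyllithium cleaves the silyl enol ether (the alkyl trimethylsilyl ether is much slower to react) and regenerates the C4=C5 lithium enolate without equilibration, and triflyl transfer from the triflimide then locks this regiochemistry as the enol triflate, which deprotonation of the ketone could not do.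

Step 8
Reactants: 13 (3R,4S)-3-(2,6-dimethoxyphenyl)-4-methyl-4-[(trimethylsilyloxy)methyl]cyclohex-1-en-1-yl trifluoromethanesulfonate
Product: 15 [(1S,2R)-2-(2,6-dimethoxyphenyl)-1,4-dimethylcyclohex-3-en-1-yl]methanol, via trimethylsilyl ether 14 (not isolated)
Conditions: MeMgBr (1.5 equiv), Fe(acac)3 (5 mol%), THF/NMP, −30 → 0 °C; then K2CO3, MeOH, rt
Reagents that add atoms: methylmagnesium bromide, C[Mg]Br
Why: Iron-catalysed Kumada-type cross-coupling of an alkenyl triflate with a methyl Grignard reagent is fast at low temperature and installs the C4 methyl with the C4=C5 alkene in place; methanolysis then removes the labile trimethylsilyl ether.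

Step 9
Reactants: 15 [(1S,2R)-2-(2,6-dimethoxyphenyl)-1,4-dimethylcyclohex-3-en-1-yl]methanol
Product: 16 (1S,2S)-2-(2,6-dimethoxyphenyl)-1,4-dimethylcyclohex-3-ene-1-carbaldehyde
Conditions: Dess–Martin periodinane, CH2Cl2, 0 °C → rt
Reagents that add atoms: none
Why: Dess–Martin oxidation of a neopentyl-type primary alcohol stops at the aldehyde, which has no α-hydrogen and cannot epimerise (the descriptor at the aryl-bearing carbon changes by priority only).

Step 10
Reactants: 17 (2,6-dimethoxyphenyl)methanol
Product: 18 5-{[(2,6-dimethoxyphenyl)methyl]sulfanyl}-1-phenyl-1H-tetrazole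
Conditions: 1-phenyl-1H-tetrazole-5-thiol, PPh3, DIAD, THF, 0 °C → rt
Reagents that add atoms: 1-phenyl-1H-tetrazole-5-thiol, Sc1nnnn1-c1ccccc1
Why: Mitsunobu thioetherification; the acidic thiol displaces the oxyphosphonium of the activated benzylic alcohol by SN2.

Step 11
Reactants: 18 5-{[(2,6-dimethoxyphenyl)methyl]sulfanyl}-1-phenyl-1H-tetrazole
Product: 19 5-{[(2,6-dimethoxyphenyl)methyl]sulfonyl}-1-phenyl-1H-tetrazole
Conditions: 30% H2O2, (NH4)6Mo7O24·4H2O (10 mol%), EtOH, 0 °C → rt
Reagents that add atoms: hydrogen peroxide, OO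
Why: Molybdate-catalysed peroxide oxidation takes the sulfide through the sulfoxide to the sulfone without attacking the electron-rich ring.

Step 12
Reactants: 16 (1S,2S)-2-(2,6-dimethoxyphenyl)-1,4-dimethylcyclohex-3-ene-1-carbaldehyde; 19 5-{[(2,6-dimethoxyphenyl)methyl]sulfonyl}-1-phenyl-1H-tetrazole
Product: 20 2-[(E)-2-[(1R,2R)-2-(2,6-dimethoxyphenyl)-1,4-dimethylcyclohex-3-en-1-yl]ethenyl]-1,3-dimethoxybenzene
Conditions: 19, KHMDS, DME, −60 °C; then 16, −60 °C → rt
Reagents that add atoms: none
Why: Julia–Kocienski olefination; the potassium sulfonyl carbanion adds to the non-enolisable aldehyde, Smiles rearrangement and loss of SO2 and tetrazolone give the alkene, and the quaternary C1 together with the di-ortho-substituted aryl group should enforce the E geometry while both ring stereocentres stay untouched.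

Step 13
Reactants: 20 2-[(E)-2-[(1R,2R)-2-(2,6-dimethoxyphenyl)-1,4-dimethylcyclohex-3-en-1-yl]ethenyl]-1,3-dimethoxybenzene
Product: 21 2-[(E)-2-[(1R,2R)-2-(2-hydroxy-6-methoxyphenyl)-1,4-dimethylcyclohex-3-en-1-yl]ethenyl]-3-methoxyphenol
Conditions: NaSEt (8 equiv), DMF, 130 °C
Reagents that add atoms: none
Why: SN2 attack of thiolate on methyl cleaves one aryl methyl ether per ring, because the phenoxide formed deactivates the second methoxy group of the same ring and the two methoxy groups of each ring are interchangeable by rotation; the basic conditions avoid acid-induced addition of a phenol to the C4=C5 alkene.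

Step 14
Reactants: 21 2-[(E)-2-[(1R,2R)-2-(2-hydroxy-6-methoxyphenyl)-1,4-dimethylcyclohex-3-en-1-yl]ethenyl]-3-methoxyphenol
Product: 22 3-[(E)-2-[(1R,2R)-2-(3-formyl-2-hydroxy-6-methoxyphenyl)-1,4-dimethylcyclohex-3-en-1-yl]ethenyl]-2-hydroxy-4-methoxybenzaldehyde
Conditions: MgCl2, Et3N, (CH2O)n, MeCN, reflux; aq. citric acid work-up
Reagents that add atoms: paraformaldehyde (as formaldehyde), C=O
Why: Magnesium-phenoxide-mediated ortho-formylation (Casnati–Skattebøl reaction) delivers formaldehyde through a chelate only to the free position ortho to each hydroxyl (para to methoxy), and a second formaldehyde oxidises the benzylic alkoxide to the aldehyde.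

Step 15
Reactants: 22 3-[(E)-2-[(1R,2R)-2-(3-formyl-2-hydroxy-6-methoxyphenyl)-1,4-dimethylcyclohex-3-en-1-yl]ethenyl]-2-hydroxy-4-methoxybenzaldehyde
Product: 23 8-[(E)-2-[(1R,2R)-2-(7-methoxy-2-oxo-2H-chromen-8-yl)-1,4-dimethylcyclohex-3-en-1-yl]ethenyl]-7-methoxy-2H-chromen-2-one (CNP0156435.1)
Conditions: Ph3P=C=C=O (2.5 equiv), toluene, 100 °C
Reagents that add atoms: (triphenylphosphoranylidene)ketene, O=C=C=P(c1ccccc1)(c1ccccc1)c1ccccc1
Why: Each phenol adds to the slender ketene ylide to give an aryl (triphenylphosphoranylidene)acetate, which closes by intramolecular Wittig reaction onto the ortho formyl group (the ring forces the Z alkene), forming both pyranone rings at a temperature too low for a [3,3] shift of the 1,5-diene Cb=Ca–C1–C6–C5=C4.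

## Compound list

1 | methyl 3-hydroxy-2-methylpropanoate (racemic) | COC(=O)C(C)CO | starting material
2 | methyl 3-[(tert-butyldimethylsilyl)oxy]-2-methylpropanoate (racemic) | COC(=O)C(C)CO[Si](C)(C)C(C)(C)C | intermediate
3 | 3-[(tert-butyldimethylsilyl)oxy]-2-methylpropanal (racemic) | CC(CO[Si](C)(C)C(C)(C)C)C=O | intermediate
4 | but-3-en-2-one | CC(=O)C=C | starting material
5 | (R)-2-{[(tert-butyldimethylsilyl)oxy]methyl}-2-methyl-5-oxohexanal | CC(C)(C)[Si](C)(C)OC[C@@](C=O)(C)CCC(C)=O | intermediate
6 | (S)-4-{[(tert-butyldimethylsilyl)oxy]methyl}-4-methylcyclohex-2-en-1-one | CC(C)(C)[Si](C)(C)OC[C@@]1(C)CCC(=O)C=C1 | intermediate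
7 | (S)-4-(hydroxymethyl)-4-methylcyclohex-2-en-1-one | OC[C@@]1(C)CCC(=O)C=C1 | intermediate
8 | 2-bromo-1,3-dimethoxybenzene | COc1cccc(OC)c1Br | starting material
9 | (2,6-dimethoxyphenyl)magnesium bromide | COc1cccc(OC)c1[Mg]Br | intermediate
10 | bis(bromomagnesium) enolate–alkoxide of (3R,4S)-3-(2,6-dimethoxyphenyl)-4-(hydroxymethyl)-4-methylcyclohexanone (C4=C5 enolate) | Br[Mg]OC[C@@]1(C)CCC(O[Mg]Br)=C[C@H]1c1c(OC)cccc1OC | intermediate
11 | {[(1S,2R)-2-(2,6-dimethoxyphenyl)-1-methyl-4-(trimethylsilyloxy)cyclohex-3-en-1-yl]methoxy}trimethylsilane | C[Si](C)(C)OC[C@@]1(C)CCC(O[Si](C)(C)C)=C[C@H]1c1c(OC)cccc1OC | intermediate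
12 | lithium (3R,4S)-3-(2,6-dimethoxyphenyl)-4-methyl-4-[(trimethylsilyloxy)methyl]cyclohex-1-en-1-olate | C[Si](C)(C)OC[C@@]1(C)CCC(O[Li])=C[C@H]1c1c(OC)cccc1OC | intermediate
13 | (3R,4S)-3-(2,6-dimethoxyphenyl)-4-methyl-4-[(trimethylsilyloxy)methyl]cyclohex-1-en-1-yl trifluoromethanesulfonate | C[Si](C)(C)OC[C@@]1(C)CCC(OS(=O)(=O)C(F)(F)F)=C[C@H]1c1c(OC)cccc1OC | intermediate
14 | {[(1S,2R)-2-(2,6-dimethoxyphenyl)-1,4-dimethylcyclohex-3-en-1-yl]methoxy}trimethylsilane | C[Si](C)(C)OC[C@@]1(C)CCC(C)=C[C@H]1c1c(OC)cccc1OC | intermediate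
15 | [(1S,2R)-2-(2,6-dimethoxyphenyl)-1,4-dimethylcyclohex-3-en-1-yl]methanol | OC[C@@]1(C)CCC(C)=C[C@H]1c1c(OC)cccc1OC | intermediate
16 | (1S,2S)-2-(2,6-dimethoxyphenyl)-1,4-dimethylcyclohex-3-ene-1-carbaldehyde | O=C[C@@]1(C)CCC(C)=C[C@H]1c1c(OC)cccc1OC | intermediate
17 | (2,6-dimethoxyphenyl)methanol | COc1cccc(OC)c1CO | starting material
18 | 5-{[(2,6-dimethoxyphenyl)methyl]sulfanyl}-1-phenyl-1H-tetrazole | COc1cccc(OC)c1CSc1nnnn1-c1ccccc1 | intermediate
19 | 5-{[(2,6-dimethoxyphenyl)methyl]sulfonyl}-1-phenyl-1H-tetrazole | COc1cccc(OC)c1CS(=O)(=O)c1nnnn1-c1ccccc1 | intermediate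
20 | 2-[(E)-2-[(1R,2R)-2-(2,6-dimethoxyphenyl)-1,4-dimethylcyclohex-3-en-1-yl]ethenyl]-1,3-dimethoxybenzene | COc1cccc(OC)c1/C=C/[C@@]1(C)CCC(C)=C[C@H]1c1c(OC)cccc1OC | intermediate
21 | 2-[(E)-2-[(1R,2R)-2-(2-hydroxy-6-methoxyphenyl)-1,4-dimethylcyclohex-3-en-1-yl]ethenyl]-3-methoxyphenol | COc1cccc(O)c1/C=C/[C@@]1(C)CCC(C)=C[C@H]1c1c(O)cccc1OC | intermediate
22 | 3-[(E)-2-[(1R,2R)-2-(3-formyl-2-hydroxy-6-methoxyphenyl)-1,4-dimethylcyclohex-3-en-1-yl]ethenyl]-2-hydroxy-4-methoxybenzaldehyde | COc1ccc(C=O)c(O)c1/C=C/[C@@]1(C)CCC(C)=C[C@H]1c1c(OC)ccc(C=O)c1O | intermediate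
23 | 8-[(E)-2-[(1R,2R)-2-(7-methoxy-2-oxo-2H-chromen-8-yl)-1,4-dimethylcyclohex-3-en-1-yl]ethenyl]-7-methoxy-2H-chromen-2-one | COc1ccc2ccc(=O)oc2c1/C=C/[C@@]1(C)CCC(C)=C[C@H]1c1c(OC)ccc2ccc(=O)oc12 | target

## Step count and risk

Total step count: 15. Longest linear sequence: 12 steps (steps 1–4, 6–9, 12–15, from compound 1). Side branches: step 5 (one step) and steps 10–11 (two steps).

Steps most likely to fail:

1. Step 6 (proposed new method). The di-ortho-substituted aryl group may not be transferred to the neopentyl-type C6 within the magnesium alkoxide. Direct 1,2-addition to the carbonyl, loss of formaldehyde from the alkoxide by vinylogous retro-aldol cleavage, or incomplete silylation of the magnesium enolate may then take over. The fallback replaces substrate-directed delivery by catalyst control on the silyl ether, using known reaction types. It sets out from 6 and 9 and comes back at 15. Reagent 9 is transmetalated with ZnCl2 to (2,6-dimethoxyphenyl)zinc chloride F1. Rhodium/BINAP-catalysed asymmetric 1,4-addition of F1 to 6 in the presence of TMSCl, with the ligand antipode chosen so that the aryl enters syn to the silyloxymethyl arm, should give tert-butyl{[(1S,2R)-2-(2,6-dimethoxyphenyl)-1-methyl-4-(trimethylsilyloxy)cyclohex-3-en-1-yl]methoxy}dimethylsilane F2. The weak intrinsic bias between methyl and silyloxymethyl should let the catalyst dominate. Enolate regeneration with MeLi and triflation with PhNTf2 should then give (3R,4S)-4-{[(tert-butyldimethylsilyl)oxy]methyl}-3-(2,6-dimethoxyphenyl)-4-methylcyclohex-1-en-1-yl trifluoromethanesulfonate F3. Iron-catalysed coupling with MeMgBr should give tert-butyl{[(1S,2R)-2-(2,6-dimethoxyphenyl)-1,4-dimethylcyclohex-3-en-1-yl]methoxy}dimethylsilane F4, and HF·pyridine releases 15.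

2. Step 3 (key step). Enantiofacial discrimination between methyl and silyloxymethyl in the enamine may be poor (an E/Z enamine mixture). The sequence may also stall at keto-aldehyde 5, or silanolate may be lost by β-elimination. The fallback gives up asymmetric catalysis for resolution. It sets out from 3 and 4 and comes back at 6. A Stork enamine Robinson annulation (pyrrolidine, then buffered AcOH/NaOAc hydrolysis and aldol condensation) should give racemic 4-{[(tert-butyldimethylsilyl)oxy]methyl}-4-methylcyclohex-2-en-1-one F5. Preparative chromatography on a chiral stationary phase then separates the (S)-enantiomer 6.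

3. Step 12. Addition of the hindered sulfonyl carbanion to the neopentyl-type aldehyde, which sits cis to the di-ortho-substituted aryl group, may be slow, or the elimination may give an E/Z mixture. The fallback moves the bond formation from Ca=Cb to Cb–aryl. It sets out from 16 and comes back at 20. Wittig methylenation (Ph3P=CH2, THF) should give 2-[(1R,6R)-6-ethenyl-3,6-dimethylcyclohex-2-en-1-yl]-1,3-dimethoxybenzene F6. A Heck reaction of F6 with commercial 2-iodo-1,3-dimethoxybenzene (Pd2(dba)3, P(t-Bu)3, Cy2NMe, dioxane, 90 °C) can only give the E alkene of 20, because the quaternary C1 offers no alternative β-hydrogen.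

Further compounds
F1 | step 6 | (2,6-dimethoxyphenyl)zinc chloride | COc1cccc(OC)c1[Zn]Cl
F2 | step 6 | tert-butyl{[(1S,2R)-2-(2,6-dimethoxyphenyl)-1-methyl-4-(trimethylsilyloxy)cyclohex-3-en-1-yl]methoxy}dimethylsilane | CC(C)(C)[Si](C)(C)OC[C@@]1(C)CCC(O[Si](C)(C)C)=C[C@H]1c1c(OC)cccc1OC
F3 | step 6 | (3R,4S)-4-{[(tert-butyldimethylsilyl)oxy]methyl}-3-(2,6-dimethoxyphenyl)-4-methylcyclohex-1-en-1-yl trifluoromethanesulfonate | CC(C)(C)[Si](C)(C)OC[C@@]1(C)CCC(OS(=O)(=O)C(F)(F)F)=C[C@H]1c1c(OC)cccc1OC
F4 | step 6 | tert-butyl{[(1S,2R)-2-(2,6-dimethoxyphenyl)-1,4-dimethylcyclohex-3-en-1-yl]methoxy}dimethylsilane | CC(C)(C)[Si](C)(C)OC[C@@]1(C)CCC(C)=C[C@H]1c1c(OC)cccc1OC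
F5 | step 3 | racemic 4-{[(tert-butyldimethylsilyl)oxy]methyl}-4-methylcyclohex-2-en-1-one | CC(C)(C)[Si](C)(C)OCC1(C)CCC(=O)C=C1
F6 | step 12 | 2-[(1R,6R)-6-ethenyl-3,6-dimethylcyclohex-2-en-1-yl]-1,3-dimethoxybenzene | C=C[C@@]1(C)CCC(C)=C[C@H]1c1c(OC)cccc1OC
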